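**Plan**

Numbering: ring A = C1 (ring C=O), C2 (bears butanoyl), C3 (C–OH), C4 (quaternary: Me, prenyl), C5 (C–OH), C6 (bears the CH2 bridge). Ring B is the aromatic ring.
Enabling feature: ring A is a cyclic tri-β-carbonyl array. C4–C5 is an α,α-disubstituted acetic acid unit (nucleophilic C4, acyl C5) and C3–C2–C1–C6 is a 2-acyl-3-oxo acid chain (acyl C3, enolisable C6). Both C3–C4 and C5–C6 therefore have Claisen polarity and can be made together.
Retrosynthesis: the helpers go first (two methoxymethyl ethers, the isoxazole nitrogen, prenyl back to CHO). One cut through C3–C4 and C5–C6 (formal [4+2]) then gives two partners. The first is an isoxazole-4-carbonyl chloride that masks the C1 and butanoyl carbonyls and already carries the bridge CH2 and ring B. The second is an α-methyl-γ-menthyloxy-γ-butyrolactone, a temporary ring that fixes the enolate geometry and stores the prenyl CH2–CH as a latent aldehyde.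
Forward order: ring B ketone, chromanone (brings in the bridge carbon), β-keto ester, isoxazole. Ring A then closes in one pot, the prenyl group comes from a Wittig reaction, and N–O cleavage plus hydrolysis unveil the triketone and the phenols.
Stereochemistry: C4 is the only stereocentre. It is set in the key step by acylation of the lactone enolate anti to the (5S)-menthyloxy group, which comes from (+)-menthol and is expelled in the same operation.

Key step: step 11

Assumption: the target is a set of rapidly interconverting enol tautomers, the drawn one is used throughout, and C4 (R in that tautomer) is its only fixed stereocentre; 5-hydroxyfuran-2(5H)-one and (+)-menthol are taken as purchasable.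

**Step 1**
Reactants: 1 5-methoxyresorcinol; 2 butanoic acid
Product: 3 1-(2,4-dihydroxy-6-methoxyphenyl)butan-1-one
Conditions: BF3·OEt2 (solvent), 85 °C; then aq NaOAc
Reagents that add atoms: none
Why: Friedel–Crafts acylation of a highly activated arene, in which attack at either of the two equivalent positions para to a free hydroxyl (between OH and OMe) should dominate over attack between the two hydroxyls, the minor symmetrical ketone being removed by chromatography.

**Step 2**
Reactants: 3 1-(2,4-dihydroxy-6-methoxyphenyl)butan-1-one; 4 Meldrum's acid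
Product: 6 6-butanoyl-5-hydroxy-7-methoxychroman-2-one, via methylene Meldrum's acid 5 (not isolated)
Conditions: (CH2O)n, pyridine, 60 then 100 °C
Reagents that add atoms: formaldehyde (from paraformaldehyde) C=O
Why: Knoevenagel condensation gives the strong Michael acceptor 5, which in a Yonemitsu-type three-component reaction should be attacked by the most nucleophilic ring carbon of 3 (C3, between the two hydroxyls), after which lactonisation with loss of acetone and decarboxylation give the chromanone; closure onto the other flanking hydroxyl would give a lactone isomer that converges to the same compound in step 3.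

**Step 3**
Reactants: 6 6-butanoyl-5-hydroxy-7-methoxychroman-2-one
Product: 8 methyl 3-[3-butanoyl-4-methoxy-2,6-bis(methoxymethoxy)phenyl]propanoate, via disodium bis-phenoxide 7 (not isolated)
Conditions: NaOMe (2.2 equiv), MeOH, 0 °C to rt; evaporate; MOMCl (3 equiv), DMF, 0 °C to rt
Reagents that add atoms: sodium methoxide C[O-].[Na+]; chloromethyl methyl ether COCCl
Why: Transesterification opens the aryl lactone irreversibly because phenoxide is a far weaker base than methoxide, and Williamson-type O-alkylation of both phenoxides of 7 then blocks relactonisation and removes all acidic OH groups.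

**Step 4**
Reactants: 8 methyl 3-[3-butanoyl-4-methoxy-2,6-bis(methoxymethoxy)phenyl]propanoate; 9 ethyl acetate
Product: 11 ethyl 5-[3-butanoyl-4-methoxy-2,6-bis(methoxymethoxy)phenyl]-3-oxopentanoate, via lithio ethyl acetate 10 (not isolated)
Conditions: 9 (3.5 equiv), LiN(iPr)2 (3.3 equiv), THF, −78 °C; then 8, −78 to −30 °C; AcOH
Reagents that add atoms: none
Why: Crossed Claisen condensation of an unhindered methyl ester with excess lithio ethyl acetate, driven by deprotonation of the β-keto ester formed, while the di-ortho-substituted aryl ketone is too hindered to be attacked.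

**Step 5**
Reactants: 11 ethyl 5-[3-butanoyl-4-methoxy-2,6-bis(methoxymethoxy)phenyl]-3-oxopentanoate; 12 butanal oxime
Product: 15 ethyl 5-{2-[3-butanoyl-4-methoxy-2,6-bis(methoxymethoxy)phenyl]ethyl}-3-propylisoxazole-4-carboxylate, via hydroximoyl chloride 13 (not isolated), via butanenitrile oxide 14 (not isolated)
Conditions: 12, N-chlorosuccinimide, DMF, rt to 40 °C until the chlorinating agent is consumed; then 11, NaOEt, EtOH, 0 °C to rt
Reagents that add atoms: none
Why: Chlorination of the aldoxime and dehydrochlorination give nitrile oxide 14, whose 1,3-dipolar cycloaddition to the enolate of the β-keto ester followed by loss of water is the standard regiospecific route to 3,5-disubstituted isoxazole-4-carboxylates (nitrile oxide carbon to the nucleophilic α-carbon, oxygen to the ketone carbon).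

**Step 6**
Reactants: 15 ethyl 5-{2-[3-butanoyl-4-methoxy-2,6-bis(methoxymethoxy)phenyl]ethyl}-3-propylisoxazole-4-carboxylate
Product: 16 5-{2-[3-butanoyl-4-methoxy-2,6-bis(methoxymethoxy)phenyl]ethyl}-3-propylisoxazole-4-carboxylic acid
Conditions: NaOH, EtOH/H2O, 60 °C; then 1 M HCl to pH 4, 0 °C
Reagents that add atoms: sodium hydroxide [OH-].[Na+]
Why: Saponification, to which 3,5-disubstituted isoxazoles, methoxymethyl ethers and the hindered aryl ketone are stable.

**Step 7**
Reactants: 16 5-{2-[3-butanoyl-4-methoxy-2,6-bis(methoxymethoxy)phenyl]ethyl}-3-propylisoxazole-4-carboxylic acid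
Product: 17 5-{2-[3-butanoyl-4-methoxy-2,6-bis(methoxymethoxy)phenyl]ethyl}-3-propylisoxazole-4-carbonyl chloride
Conditions: 1-chloro-N,N,2-trimethylprop-1-en-1-amine (1.2 equiv), CH2Cl2, 0 °C to rt; evaporate, use crude
Reagents that add atoms: 1-chloro-N,N,2-trimethylprop-1-en-1-amine CC(C)=C(Cl)N(C)C
Why: Acid chloride formation with an α-chloroenamine runs under neutral conditions without free HCl, so the methoxymethyl ethers should survive.

**Step 8**
Reactants: 18 5-hydroxyfuran-2(5H)-one (racemic); 19 (+)-menthol
Product: 20 (5S)-5-[(1S,2R,5S)-menthyloxy]furan-2(5H)-one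
Conditions: camphorsulfonic acid (cat.), toluene, reflux, water separator; crystallise from hexane, re-equilibrate the mother liquor with acid
Reagents that add atoms: none
Why: Acid-catalysed acetalisation of the pseudo-acid, in which the acetal centre equilibrates and the (5S) diastereomer, the mirror image of the well-known crystalline (5R) adduct of (−)-menthol, is harvested by crystallisation-induced diastereomer transformation.

**Step 9**
Reactants: 20 (5S)-5-[(1S,2R,5S)-menthyloxy]furan-2(5H)-one
Product: 21 (5S)-5-[(1S,2R,5S)-menthyloxy]dihydrofuran-2(3H)-one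
Conditions: H2 (1 atm), Pd/C, EtOAc, rt
Reagents that add atoms: none
Why: Heterogeneous catalytic hydrogenation of the conjugated C=C bond, which does not touch the acetal stereocentre.

**Step 10**
Reactants: 21 (5S)-5-[(1S,2R,5S)-menthyloxy]dihydrofuran-2(3H)-one
Product: 23 (3R,5S)-3-methyl-5-[(1S,2R,5S)-menthyloxy]dihydrofuran-2(3H)-one, via lithium enolate 22 (not isolated)
Conditions: LiN(iPr)2, THF, −78 °C; MeI, −78 to −40 °C
Reagents that add atoms: iodomethane CI
Why: Alkylation of a lactone enolate, expected mainly anti to the menthyloxy group, the configuration at C3 of the lactone being irrelevant because it is erased in step 11.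

**Step 11**
Reactants: 17 5-{2-[3-butanoyl-4-methoxy-2,6-bis(methoxymethoxy)phenyl]ethyl}-3-propylisoxazole-4-carbonyl chloride; 23 (3R,5S)-3-methyl-5-[(1S,2R,5S)-menthyloxy]dihydrofuran-2(3H)-one
Product: 27 2-[(5R)-7-{[3-butanoyl-4-methoxy-2,6-bis(methoxymethoxy)phenyl]methyl}-6-hydroxy-5-methyl-4-oxo-3-propyl-4,5-dihydro-1,2-benzoxazol-5-yl]acetaldehyde, via lithium enolate 24 (not isolated), via keto lactone 25 (not isolated), via ring-closed hemiacetal 26 (not isolated)
Conditions: 23 (1.2 equiv), LiN(iPr)2 (1.15 equiv), THF, −78 °C; 17 in THF, −78 °C, 30 min; KN(SiMe3)2 (1.1 equiv), −78 to −20 °C; AcOH, then pH 6 buffer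
Reagents that add atoms: none
Why: Proposed new method: enolate 24 is C-acylated at C4 by acid chloride 17 (C3–C4), KN(SiMe3)2 then removes a proton from the CH2 on isoxazole C5 (future C6), which the new C3 ketone acidifies vinylogously, this extended enolate attacks the lactone carbonyl (C5–C6), and the expelled hemiacetal alkoxide of 26 collapses to the aldehyde and menthoxide, which deprotonates the new vinylogous acid and makes the sequence irreversible. The closest known reaction types are the C-acylation of lithium ester enolates with acid chlorides, the lateral metalation of 5-alkylisoxazoles and toluate-anion annulations of the Staunton–Weinreb kind, in which a benzylic anion ortho to an acyl group closes a six-membered ring by Claisen condensation; new is their union into a formal [4+2] on a pseudo-ester lactone that releases its own auxiliary. Ring A closes in a 6-(enolendo)-exo-trig Dieckmann-type mode, the only one open because the α-carbon of the dienolate is the fully substituted C4 of the isoxazole, while the lactone ring opens. The single new stereocentre C4 is controlled by the (5S)-acetal carbon: the ring fixes the geometry of the tetrasubstituted enolate and the pseudo-axial menthyloxy group (anomeric effect) covers one face, so the acyl group should enter anti and give (3S,5S)-25, which maps onto (R)-C4 of the target and, being quaternary, cannot epimerise afterwards. The step needs C- over O-acylation (lithium counter-ion, THF, low temperature), deprotonation at the isoxazole C5 side chain and not at the C3 propyl group or next to the aryl ketone (only the former is conjugated with the C3 carbonyl), and no excess strong base once the aldehyde is free (one equivalent suffices because menthoxide is regenerated).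

**Step 12**
Reactants: 27 2-[(5R)-7-{[3-butanoyl-4-methoxy-2,6-bis(methoxymethoxy)phenyl]methyl}-6-hydroxy-5-methyl-4-oxo-3-propyl-4,5-dihydro-1,2-benzoxazol-5-yl]acetaldehyde; 28 isopropyltriphenylphosphonium iodide
Product: 30 (5R)-7-{[3-butanoyl-4-methoxy-2,6-bis(methoxymethoxy)phenyl]methyl}-6-hydroxy-5-methyl-5-(3-methylbut-2-enyl)-3-propyl-1,2-benzoxazol-4(5H)-one, via isopropylidene ylide 29 (not isolated)
Conditions: 28 (3 equiv), n-BuLi (2.9 equiv), THF, 0 °C; then 27, −78 °C to rt
Reagents that add atoms: none
Why: Wittig olefination with a non-stabilised ylide, the first equivalent of which only deprotonates the acidic enol and so protects ring A as its anion, while the hindered ketones do not compete with the aldehyde and the isopropylidene terminus raises no question of alkene geometry.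

**Step 13**
Reactants: 30 (5R)-7-{[3-butanoyl-4-methoxy-2,6-bis(methoxymethoxy)phenyl]methyl}-6-hydroxy-5-methyl-5-(3-methylbut-2-enyl)-3-propyl-1,2-benzoxazol-4(5H)-one
Product: 31 (4R)-enaminodiketone (drawn as imino-enol tautomer): 6-{[3-butanoyl-4-methoxy-2,6-bis(methoxymethoxy)phenyl]methyl}-3,5-dihydroxy-2-(1-iminobutyl)-4-methyl-4-(3-methylbut-2-enyl)cyclohexa-2,5-dien-1-one
Conditions: Mo(CO)6 (1 equiv), MeCN/H2O, 80 °C
Reagents that add atoms: none
Why: Reductive N–O cleavage of an isoxazole by zerovalent molybdenum and water gives the β-amino enone and, unlike hydrogenolysis, leaves the trisubstituted alkene, the ketones and the acetal-type protecting groups untouched.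

**Step 14**
Reactants: 31 (4R)-enaminodiketone
Product: 32 (4R)-2-butanoyl-6-[(3-butanoyl-2,6-dihydroxy-4-methoxyphenyl)methyl]-3,5-dihydroxy-4-methyl-4-(3-methylbut-2-enyl)cyclohexa-2,5-dien-1-one (target)
Conditions: 2 M aq HCl/THF, 45 °C
Reagents that add atoms: water O
Why: Acid hydrolysis of the primary enaminodiketone (the known way from reductively opened 4-acylisoxazoles to 2-acylcyclohexane-1,3-diones) and of both methoxymethyl ethers in one operation, in acid dilute enough that the prenyl double bond should not be protonated, C4 being quaternary and unaffected.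

**Compound list**

1 | 5-methoxyresorcinol | COc1cc(O)cc(O)c1 | starting material
2 | butanoic acid | CCCC(=O)O | starting material
3 | 1-(2,4-dihydroxy-6-methoxyphenyl)butan-1-one | CCCC(=O)c1c(O)cc(O)cc1OC | intermediate
4 | Meldrum's acid (2,2-dimethyl-1,3-dioxane-4,6-dione) | CC1(C)OC(=O)CC(=O)O1 | starting material
5 | methylene Meldrum's acid (2,2-dimethyl-5-methylidene-1,3-dioxane-4,6-dione), not isolated | C=C1C(=O)OC(C)(C)OC1=O | intermediate
6 | 6-butanoyl-5-hydroxy-7-methoxychroman-2-one | CCCC(=O)c1c(OC)cc2OC(=O)CCc2c1O | intermediate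
7 | disodium salt of methyl 3-(3-butanoyl-2,6-dihydroxy-4-methoxyphenyl)propanoate, not isolated | COC(=O)CCc1c([O-])cc(OC)c(C(=O)CCC)c1[O-].[Na+].[Na+] | intermediate
8 | methyl 3-[3-butanoyl-4-methoxy-2,6-bis(methoxymethoxy)phenyl]propanoate | COC(=O)CCc1c(OCOC)cc(OC)c(C(=O)CCC)c1OCOC | intermediate
9 | ethyl acetate | CCOC(C)=O | starting material
10 | lithium enolate of ethyl acetate, not isolated | [Li+].C=C([O-])OCC | intermediate
11 | ethyl 5-[3-butanoyl-4-methoxy-2,6-bis(methoxymethoxy)phenyl]-3-oxopentanoate | CCOC(=O)CC(=O)CCc1c(OCOC)cc(OC)c(C(=O)CCC)c1OCOC | intermediate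
12 | butanal oxime (E/Z mixture) | CCCC=NO | starting material
13 | (Z)-N-hydroxybutanimidoyl chloride, not isolated | CCC/C(Cl)=N/O | intermediate
14 | butanenitrile oxide, not isolated | CCCC#[N+][O-] | intermediate
15 | ethyl 5-{2-[3-butanoyl-4-methoxy-2,6-bis(methoxymethoxy)phenyl]ethyl}-3-propylisoxazole-4-carboxylate | CCCc1noc(CCc2c(OCOC)cc(OC)c(C(=O)CCC)c2OCOC)c1C(=O)OCC | intermediate
16 | 5-{2-[3-butanoyl-4-methoxy-2,6-bis(methoxymethoxy)phenyl]ethyl}-3-propylisoxazole-4-carboxylic acid | CCCc1noc(CCc2c(OCOC)cc(OC)c(C(=O)CCC)c2OCOC)c1C(=O)O | intermediate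
17 | 5-{2-[3-butanoyl-4-methoxy-2,6-bis(methoxymethoxy)phenyl]ethyl}-3-propylisoxazole-4-carbonyl chloride | CCCc1noc(CCc2c(OCOC)cc(OC)c(C(=O)CCC)c2OCOC)c1C(Cl)=O | intermediate
18 | 5-hydroxyfuran-2(5H)-one (racemic) | OC1OC(=O)C=C1 | starting material
19 | (+)-menthol, (1S,2R,5S) | O[C@H]1C[C@@H](C)CC[C@@H]1C(C)C | starting material
20 | (5S)-5-[(1S,2R,5S)-menthyloxy]furan-2(5H)-one | O=C1C=C[C@@H](O[C@H]2C[C@@H](C)CC[C@@H]2C(C)C)O1 | intermediate
21 | (5S)-5-[(1S,2R,5S)-menthyloxy]dihydrofuran-2(3H)-one | O=C1CC[C@@H](O[C@H]2C[C@@H](C)CC[C@@H]2C(C)C)O1 | intermediate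
22 | lithium enolate of 21, not isolated | [Li+].[O-]C1=CC[C@@H](O[C@H]2C[C@@H](C)CC[C@@H]2C(C)C)O1 | intermediate
23 | (3R,5S)-3-methyl-5-[(1S,2R,5S)-menthyloxy]dihydrofuran-2(3H)-one (methyl trans to menthyloxy) | O=C1[C@H](C)C[C@@H](O[C@H]2C[C@@H](C)CC[C@@H]2C(C)C)O1 | intermediate
24 | lithium enolate of 23, not isolated | [Li+].[O-]C1=C(C)C[C@@H](O[C@H]2C[C@@H](C)CC[C@@H]2C(C)C)O1 | intermediate
25 | (3S,5S)-3-(isoxazole-4-carbonyl)-3-methyl-5-menthyloxy lactone (acyl trans to menthyloxy), not isolated | O=C1[C@](C)(C(=O)c2c(CCC)noc2CCc3c(OCOC)cc(OC)c(C(=O)CCC)c3OCOC)C[C@@H](O[C@H]4C[C@@H](C)CC[C@@H]4C(C)C)O1 | intermediate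
26 | ring-closed benzisoxazolone carrying the (R)-2-hydroxy-2-menthyloxyethyl (hemiacetal) side chain at C5, not isolated | CCCc1noc2c1C(=O)[C@](C)(C[C@H](O)O[C@H]3C[C@@H](C)CC[C@@H]3C(C)C)C(O)=C2Cc4c(OCOC)cc(OC)c(C(=O)CCC)c4OCOC | intermediate
27 | 2-[(5R)-7-{[3-butanoyl-4-methoxy-2,6-bis(methoxymethoxy)phenyl]methyl}-6-hydroxy-5-methyl-4-oxo-3-propyl-4,5-dihydro-1,2-benzoxazol-5-yl]acetaldehyde | CCCc1noc2c1C(=O)[C@](C)(CC=O)C(O)=C2Cc3c(OCOC)cc(OC)c(C(=O)CCC)c3OCOC | intermediate
28 | isopropyltriphenylphosphonium iodide | CC(C)[P+](c1ccccc1)(c1ccccc1)c1ccccc1.[I-] | starting material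
29 | isopropylidenetriphenylphosphorane, not isolated | CC(C)=P(c1ccccc1)(c1ccccc1)c1ccccc1 | intermediate
30 | (5R)-7-{[3-butanoyl-4-methoxy-2,6-bis(methoxymethoxy)phenyl]methyl}-6-hydroxy-5-methyl-5-(3-methylbut-2-enyl)-3-propyl-1,2-benzoxazol-4(5H)-one | CCCc1noc2c1C(=O)[C@](C)(CC=C(C)C)C(O)=C2Cc3c(OCOC)cc(OC)c(C(=O)CCC)c3OCOC | intermediate
31 | (4R)-enaminodiketone, drawn as its imino-enol tautomer | CCCC(=N)C1=C(O)[C@](C)(CC=C(C)C)C(O)=C(Cc2c(OCOC)cc(OC)c(C(=O)CCC)c2OCOC)C1=O | intermediate
32 | (4R)-2-butanoyl-6-[(3-butanoyl-2,6-dihydroxy-4-methoxyphenyl)methyl]-3,5-dihydroxy-4-methyl-4-(3-methylbut-2-enyl)cyclohexa-2,5-dien-1-one | CCCC(=O)C1=C(O)[C@](C)(CC=C(C)C)C(O)=C(Cc2c(O)cc(OC)c(C(=O)CCC)c2O)C1=O | target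

Total step count: 14
Longest linear sequence: 11 steps (steps 1 to 7, then 11 to 14)

**Steps most likely to fail**

**Step 11.** What may go wrong: poor facial selectivity in the acylation, O-acylation of the tetrasubstituted enolate, or proton transfer ahead of C–C bond formation in the one-pot cascade. The fallback sets out from 17 and comes back at 27. It splits the cascade into isolated operations that are each known on their own, and it replaces the acetal stereocontrol by a carbon-based one.
- Purchased (S)-5-(trityloxymethyl)dihydrofuran-2(3H)-one F1 is methylated (LiN(iPr)2, MeI, THF, −78 °C) to the trans-methyl lactone F2.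
- The lithium enolate of F2 is acylated with 17; anti-selective second substitution of this enolate is the classical entry to quaternary centres in this lactone series. The trityl keto lactone F3 is isolated and freed from any minor diastereomer.
- KN(SiMe3)2 (THF, −78 to 0 °C) closes ring A by lateral metalation and Claisen condensation to the trityl-protected secondary alcohol F4.
- 80% aq AcOH at 40 °C removes the trityl group to give the vicinal diol F5.
- NaIO4 (THF/H2O) cleaves the glycol to 27.

**Step 14.** What may go wrong: acid-induced cyclisation of the prenyl group onto an enol oxygen, or incomplete hydrolysis of the vinylogous amide at a temperature the alkene tolerates. The fallback sets out from 31 and comes back at 32.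
- Aqueous LiOH in THF at 50 °C hydrolyses the enaminodiketone. Under these conditions the alkene cannot be protonated, and with ring B still protected no quinone methide exchange at the bridge can start. This gives the bis(methoxymethyl) ether of the target F7.
- ZnBr2 and propane-1-thiol in CH2Cl2 at 0 °C then remove both methoxymethyl groups by a soft Lewis acid/thiol exchange without a Brønsted acid.

**Step 12.** What may go wrong: enolisation of the aldehyde by the basic, hindered ylide, or sluggish reaction of its ring-chain (lactol) form. The fallback sets out from 27 and comes back at 30. It builds the trisubstituted alkene by metathesis instead of by carbonyl olefination.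
- The small and fast methylenetriphenylphosphorane (Ph3PCH3Br, KN(SiMe3)2, THF, −78 °C to rt) gives the allyl compound F6.
- Cross-metathesis of F6 with excess 2-methylbut-2-ene (second-generation Grubbs catalyst, CH2Cl2, 40 °C) gives 30.

**Further compounds**

F1 | step 11 | (S)-5-(trityloxymethyl)dihydrofuran-2(3H)-one | O=C1CC[C@@H](COC(c2ccccc2)(c2ccccc2)c2ccccc2)O1
F2 | step 11 | (3R,5S)-3-methyl-5-(trityloxymethyl)dihydrofuran-2(3H)-one | O=C1[C@H](C)C[C@@H](COC(c2ccccc2)(c2ccccc2)c2ccccc2)O1
F3 | step 11 | (3S,5S)-3-(isoxazole-4-carbonyl)-3-methyl-5-(trityloxymethyl) lactone | O=C1[C@](C)(C(=O)c2c(CCC)noc2CCc3c(OCOC)cc(OC)c(C(=O)CCC)c3OCOC)C[C@@H](COC(c4ccccc4)(c4ccccc4)c4ccccc4)O1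
F4 | step 11 | (5R)-benzisoxazolone with a (2S)-2-hydroxy-3-(trityloxy)propyl group at C5 | CCCc1noc2c1C(=O)[C@](C)(C[C@H](O)COC(c3ccccc3)(c3ccccc3)c3ccccc3)C(O)=C2Cc4c(OCOC)cc(OC)c(C(=O)CCC)c4OCOC
F5 | step 11 | (5R)-benzisoxazolone with a (2S)-2,3-dihydroxypropyl group at C5 | CCCc1noc2c1C(=O)[C@](C)(C[C@H](O)CO)C(O)=C2Cc3c(OCOC)cc(OC)c(C(=O)CCC)c3OCOC
F6 | step 12 | (5R)-5-allyl-7-{[3-butanoyl-4-methoxy-2,6-bis(methoxymethoxy)phenyl]methyl}-6-hydroxy-5-methyl-3-propyl-1,2-benzoxazol-4(5H)-one | CCCc1noc2c1C(=O)[C@](C)(CC=C)C(O)=C2Cc3c(OCOC)cc(OC)c(C(=O)CCC)c3OCOC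
F7 | step 14 | bis(methoxymethyl) ether of the target at both ring B phenols, (4R) | CCCC(=O)C1=C(O)[C@](C)(CC=C(C)C)C(O)=C(Cc2c(OCOC)cc(OC)c(C(=O)CCC)c2OCOC)C1=O
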